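**Plan**
- Retrosynthesis first cuts the angelate acyl–O bond and the phenol protecting group, then opens the CH2=C(Ar)–CH(O) unit back to the two C–O bonds of an oxirane, then cuts the aryl–alkene C–C bond and the propargyl–prenyl C–C bond.
- Enabling feature: the exomethylene carbon, the aryl-bearing sp2 carbon and the (S)-carbinol carbon are a transposed allylic alcohol. They map onto CH2OH, C2 and C3 of a 2-aryl oxirane-2-methanol, with the benzene ring on the quaternary oxirane carbon.
- Forward: the aryl bromide (three steps from the benzaldehyde) and the enynol (one step) are joined by anti-arylmagnesiation. The oxirane, the only ring made, is closed in step 6 and reopened by zinc after iodination. Angeloylation and acetal cleavage finish.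
- Stereochemistry: the single stereocenter comes from the L-(+)-diisopropyl tartrate ligand in step 6 and is carried in a C–O bond that is never broken. The E alkene of the precursor comes from anti-addition through a magnesium chelate, and the Z ester alkene from angelic acid itself.

Key step: step 6

Assumption: the facial sense of the tartrate-controlled epoxidation is taken from the empirical rule for (E)-2-aryl-3-substituted allylic alcohols (L-(+)-tartrate giving the (2S,3S)-epoxy alcohol, as for (E)-2,3-diphenylprop-2-en-1-ol); the configuration would be checked at compound 17 and the D-(−)-ester used if the opposite sense were found.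

**Route**

Step 1
Reactants: 1 2,4-dimethoxy-3-methylbenzaldehyde
Product: 3 2,4-dimethoxy-3-methylphenol, via aryl formate 2 (not isolated)
Conditions: mCPBA, CH2Cl2, 0 °C → rt; then K2CO3 (cat.), MeOH, rt
Reagents that add atoms: mCPBA (3-chloroperoxybenzoic acid), O=C(OO)c1cccc(Cl)c1
Why: Baeyer–Villiger oxidation of an aldehyde on an electron-rich ring proceeds with aryl migration to the aryl formate, and carbonate-catalysed methanolysis of that formate should release the phenol (the Dakin-type sequence); no stereocenter is involved.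

Step 2
Reactants: 3 2,4-dimethoxy-3-methylphenol
Product: 4 1,3-dimethoxy-4-(methoxymethoxy)-2-methylbenzene
Conditions: NaH, MOMCl, THF, 0 °C → rt
Reagents that add atoms: chloromethyl methyl ether (MOMCl), COCCl
Why: Williamson-type O-alkylation of the sodium phenoxide with the reactive α-chloro ether should give the methoxymethyl acetal, which protects the phenol against the organometallic steps and serves as the directing group of step 3.

Step 3
Reactants: 4 1,3-dimethoxy-4-(methoxymethoxy)-2-methylbenzene
Product: 6 1-bromo-3,5-dimethoxy-2-(methoxymethoxy)-4-methylbenzene, via aryllithium 5 (not isolated)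
Conditions: n-BuLi, THF, 0 °C; then BrCCl2CCl2Br, −78 °C → rt
Reagents that add atoms: 1,2-dibromo-1,1,2,2-tetrachloroethane, BrC(Cl)(Cl)C(Cl)(Cl)Br
Why: Directed ortho-metalation: the chelating OCH2OCH3 group outranks a methoxy group as director, so n-BuLi should remove the ring hydrogen next to it (the only free position ortho to the acetal), and the aryllithium is brominated by halogen transfer from BrCCl2CCl2Br.

Step 4
Reactants: 7 propargyl alcohol; 8 prenyl bromide
Product: 9 6-methylhept-5-en-2-yn-1-ol
Conditions: CuI (10 mol%), K2CO3, Bu4NCl (cat.), DMF, rt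
Reagents that add atoms: none
Why: Copper-catalysed coupling of a terminal alkyne with an allylic bromide (the alkynylcopper formed under carbonate base attacks the primary carbon of prenyl bromide) should give the linear skipped enyne without protection of the hydroxyl.

Step 5
Reactants: 6 1-bromo-3,5-dimethoxy-2-(methoxymethoxy)-4-methylbenzene; 9 6-methylhept-5-en-2-yn-1-ol
Product: 13 (2E)-2-[3,5-dimethoxy-2-(methoxymethoxy)-4-methylphenyl]-6-methylhepta-2,5-dien-1-ol, via aryl Grignard reagent 10 (not isolated), via bromomagnesium alkoxide 11 (not isolated), via oxamagnesacycle 12 (not isolated)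
Conditions: 6, Mg, THF, 50 °C; then 9 (10 in 2.5-fold amount), CuI (10 mol%), THF, 0 → 45 °C; then H2O, 0 °C
Reagents that add atoms: none
Why: After Grignard formation the reagent deprotonates the hydroxyl and, under CuI catalysis, adds across the alkyne in the alkoxide-directed anti-carbomagnesiation known for propargylic alcohols: aryl goes to the carbon next to CH2O and magnesium to the far carbon within a five-membered chelate, so protonolysis with retention leaves hydrogen cis to CH2OH and fixes the E alkene.

Step 6
Reactants: 13 (2E)-2-[3,5-dimethoxy-2-(methoxymethoxy)-4-methylphenyl]-6-methylhepta-2,5-dien-1-ol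
Product: 14 [(2S,3S)-2-[3,5-dimethoxy-2-(methoxymethoxy)-4-methylphenyl]-3-(3-methylbut-2-en-1-yl)oxiran-2-yl]methanol
Conditions: Ti(OiPr)4 (10 mol%), L-(+)-diisopropyl tartrate (12 mol%), t-BuOOH (2 equiv, in decane), 4 Å MS, CH2Cl2, −25 °C
Reagents that add atoms: tert-butyl hydroperoxide, CC(C)(C)OO
Why: The primary alkoxide of 13 and tert-butyl peroxide are bound side by side on the tetravalent titanium centre of the Ti(OiPr)4/L-(+)-diisopropyl tartrate catalyst, and the activated peroxide oxygen is passed to the C2=C3 π bond in one concerted step. The closest known reaction type is the Sharpless asymmetric epoxidation of (E)-2-aryl-3-substituted allylic alcohols such as (E)-2,3-diphenylprop-2-en-1-ol. The oxirane closes by syn [2+1] oxygen-atom transfer, both C–O bonds forming on the same alkene face, one of them being the carbinol C–O bond of the target. C2 and C3 arise together: the tartrate ligand chooses the face (reagent control, the L-(+)-ester leading to the 2S,3S isomer for this substitution pattern) and the E geometry of 13 fixes their relative configuration. The step needs site selectivity over the equally substituted prenyl alkene, secured because only the alkene next to the titanium-bound CH2OH is within reach of the peroxide, and high enantioface selectivity, favoured by hydrogen being cis to CH2OH. Catalytic titanium, molecular sieves and low temperature should keep the electron-rich benzylic oxirane from opening.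

Step 7
Reactants: 14 [(2S,3S)-2-[3,5-dimethoxy-2-(methoxymethoxy)-4-methylphenyl]-3-(3-methylbut-2-en-1-yl)oxiran-2-yl]methanol
Product: 15 (2R,3S)-2-(iodomethyl)-2-[3,5-dimethoxy-2-(methoxymethoxy)-4-methylphenyl]-3-(3-methylbut-2-en-1-yl)oxirane
Conditions: PPh3, I2, imidazole, CH2Cl2, 0 °C, dark
Reagents that add atoms: iodine, II
Why: Appel-type iodination (PPh3/I2 buffered by imidazole) converts the primary alcohol through its alkoxyphosphonium salt into the iodide by SN2 attack at CH2, leaving both oxirane carbons untouched, so only the C2 descriptor changes (S to R) because CH2I now outranks the ring carbon.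

Step 8
Reactants: 15 (2R,3S)-2-(iodomethyl)-2-[3,5-dimethoxy-2-(methoxymethoxy)-4-methylphenyl]-3-(3-methylbut-2-en-1-yl)oxirane
Product: 17 (3S)-2-[3,5-dimethoxy-2-(methoxymethoxy)-4-methylphenyl]-6-methylhepta-1,5-dien-3-ol, via iodozinc alkoxide 16 (not isolated)
Conditions: Zn dust (activated), EtOH, 70 °C; then H2O
Reagents that add atoms: none
Why: Zinc inserts into the C–I bond and the resulting β-oxido organozinc eliminates at once with cleavage of the C2–O bond (reductive opening of a 2,3-epoxy iodide), which creates the exomethylene group and leaves the C3–O bond, and with it the S configuration, intact.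

Step 9
Reactants: 17 (3S)-2-[3,5-dimethoxy-2-(methoxymethoxy)-4-methylphenyl]-6-methylhepta-1,5-dien-3-ol; 18 angelic acid
Product: 20 (3S)-2-[3,5-dimethoxy-2-(methoxymethoxy)-4-methylphenyl]-6-methylhepta-1,5-dien-3-yl (2Z)-2-methylbut-2-enoate, via mixed anhydride 19 (not isolated)
Conditions: 18, 2,4,6-Cl3C6H2COCl, Et3N, toluene, rt; then 17, toluene, 75 °C
Reagents that add atoms: none
Why: Yamaguchi esterification: the alcohol attacks the angeloyl carbonyl of the mixed anhydride because the other carbonyl is shielded by two ortho chlorines, and running the acylation without a nucleophilic catalyst is the established way to keep the Z geometry of angelates; the carbinol C–O bond is not broken, so the S center is retained.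

Step 10
Reactants: 20 (3S)-2-[3,5-dimethoxy-2-(methoxymethoxy)-4-methylphenyl]-6-methylhepta-1,5-dien-3-yl (2Z)-2-methylbut-2-enoate
Product: 21 (3S)-2-(2-hydroxy-3,5-dimethoxy-4-methylphenyl)-6-methylhepta-1,5-dien-3-yl (2Z)-2-methylbut-2-enoate
Conditions: HCl (0.5 M in MeOH), MeOH, 0 °C → rt
Reagents that add atoms: none
Why: Acid-catalysed transacetalisation of the aryl methoxymethyl ether with methanol should free the phenol under conditions mild enough to spare the angelate, the allylic C–O bond and the other alkenes, and no bond at the stereocenter is touched.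

**Compound list**

1 | 2,4-dimethoxy-3-methylbenzaldehyde | COc1ccc(C=O)c(OC)c1C | starting material
2 | 2,4-dimethoxy-3-methylphenyl formate | COc1ccc(OC=O)c(OC)c1C | intermediate
3 | 2,4-dimethoxy-3-methylphenol | COc1ccc(O)c(OC)c1C | intermediate
4 | 1,3-dimethoxy-4-(methoxymethoxy)-2-methylbenzene | COCOc1ccc(OC)c(C)c1OC | intermediate
5 | [3,5-dimethoxy-2-(methoxymethoxy)-4-methylphenyl]lithium | [Li]c1cc(OC)c(C)c(OC)c1OCOC | intermediate
6 | 1-bromo-3,5-dimethoxy-2-(methoxymethoxy)-4-methylbenzene | Brc1cc(OC)c(C)c(OC)c1OCOC | intermediate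
7 | propargyl alcohol (prop-2-yn-1-ol) | C#CCO | starting material
8 | prenyl bromide (1-bromo-3-methylbut-2-ene) | CC(C)=CCBr | starting material
9 | 6-methylhept-5-en-2-yn-1-ol | CC(C)=CCC#CCO | intermediate
10 | [3,5-dimethoxy-2-(methoxymethoxy)-4-methylphenyl]magnesium bromide | Br[Mg]c1cc(OC)c(C)c(OC)c1OCOC | intermediate
11 | bromomagnesium 6-methylhept-5-en-2-yn-1-olate | CC(C)=CCC#CCO[Mg]Br | intermediate
12 | 4-[3,5-dimethoxy-2-(methoxymethoxy)-4-methylphenyl]-3-(3-methylbut-2-en-1-yl)-2,5-dihydro-1,2-oxamagnesole | CC(C)=CCC1=C(c2cc(OC)c(C)c(OC)c2OCOC)CO[Mg]1 | intermediate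
13 | (2E)-2-[3,5-dimethoxy-2-(methoxymethoxy)-4-methylphenyl]-6-methylhepta-2,5-dien-1-ol | OC/C(c1cc(OC)c(C)c(OC)c1OCOC)=C/CC=C(C)C | intermediate
14 | [(2S,3S)-2-[3,5-dimethoxy-2-(methoxymethoxy)-4-methylphenyl]-3-(3-methylbut-2-en-1-yl)oxiran-2-yl]methanol | OC[C@]1(c2cc(OC)c(C)c(OC)c2OCOC)O[C@H]1CC=C(C)C | intermediate
15 | (2R,3S)-2-(iodomethyl)-2-[3,5-dimethoxy-2-(methoxymethoxy)-4-methylphenyl]-3-(3-methylbut-2-en-1-yl)oxirane | IC[C@]1(c2cc(OC)c(C)c(OC)c2OCOC)O[C@H]1CC=C(C)C | intermediate
16 | iodozinc (3S)-2-[3,5-dimethoxy-2-(methoxymethoxy)-4-methylphenyl]-6-methylhepta-1,5-dien-3-olate | C=C(c1cc(OC)c(C)c(OC)c1OCOC)[C@H](CC=C(C)C)O[Zn]I | intermediate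
17 | (3S)-2-[3,5-dimethoxy-2-(methoxymethoxy)-4-methylphenyl]-6-methylhepta-1,5-dien-3-ol | C=C(c1cc(OC)c(C)c(OC)c1OCOC)[C@H](CC=C(C)C)O | intermediate
18 | angelic acid ((2Z)-2-methylbut-2-enoic acid) | C/C=C(/C)C(=O)O | starting material
19 | (2Z)-2-methylbut-2-enoic 2,4,6-trichlorobenzoic anhydride | C/C=C(/C)C(=O)OC(=O)c1c(Cl)cc(Cl)cc1Cl | intermediate
20 | (3S)-2-[3,5-dimethoxy-2-(methoxymethoxy)-4-methylphenyl]-6-methylhepta-1,5-dien-3-yl (2Z)-2-methylbut-2-enoate | C=C(c1cc(OC)c(C)c(OC)c1OCOC)[C@H](CC=C(C)C)OC(=O)/C(C)=C\C | intermediate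
21 | (3S)-2-(2-hydroxy-3,5-dimethoxy-4-methylphenyl)-6-methylhepta-1,5-dien-3-yl (2Z)-2-methylbut-2-enoate | C=C(c1cc(OC)c(C)c(OC)c1O)[C@H](CC=C(C)C)OC(=O)/C(C)=C\C | target

**Step count and risks**

Total: 10 steps. Longest linear sequence: 9 steps (steps 1, 2, 3, 5, 6, 7, 8, 9, 10 from compound 1); step 4 is a one-step branch.

The three steps most likely to fail:

Step 5. The hindered, electron-rich aryl Grignard reagent may add sluggishly or with poor regiocontrol to the internal alkynol, and the basic medium may isomerise the skipped enyne before addition. The fallback sets out from 9 and 6 and replaces carbomagnesiation by hydrometalation and cross-coupling. Hydroxyl-directed trans-hydrostannation of 9 (Bu3SnH, [Cp*RuCl]4 cat., CH2Cl2, rt) should place tin on the carbon next to CH2OH with hydrogen anti to it, giving (2Z)-6-methyl-2-(tributylstannyl)hepta-2,5-dien-1-ol F1. Stille coupling of this stannane with 6 (Pd(PPh3)4, CuI, CsF, DMF, 45 °C) proceeds with retention of alkene geometry and returns to the route at 13.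

Step 9. Acylation of the hindered secondary alcohol may be slow, and the angeloyl unit may isomerise from Z to E (the tiglate) during activation or heating. The fallback sets out from 17 and builds the Z alkene on the ester instead of bringing it in. Coupling of 17 with 2-[bis(2,2,2-trifluoroethoxy)phosphoryl]propanoic acid (DCC, DMAP, CH2Cl2) should give (3S)-2-[3,5-dimethoxy-2-(methoxymethoxy)-4-methylphenyl]-6-methylhepta-1,5-dien-3-yl 2-[bis(2,2,2-trifluoroethoxy)phosphoryl]propanoate F2 as a mixture of epimers at the phosphonate-bearing carbon. Still–Gennari olefination of this phosphonate with acetaldehyde (KN(SiMe3)2, 18-crown-6, THF, −78 °C) is Z-selective for trisubstituted enoates and returns to the route at 20.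

Step 10. During acetal cleavage the acid may cause solvolysis or migration of the allylic angelate or its Z-to-E isomerisation. The fallback sets out from 17, moves the acetal cleavage ahead of the esterification and carries the phenol as a fluoride-labile silyl ether.
- Methanolic HCl on 17 should give 2-[(3S)-3-hydroxy-6-methylhepta-1,5-dien-2-yl]-4,6-dimethoxy-5-methylphenol F3.
- Selective silylation of the more acidic phenol (TBSCl, imidazole, DMF, 0 °C) should give (3S)-2-[2-(tert-butyldimethylsilyloxy)-3,5-dimethoxy-4-methylphenyl]-6-methylhepta-1,5-dien-3-ol F4.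
- Acylation with mixed anhydride 19 as in step 9 should give (3S)-2-[2-(tert-butyldimethylsilyloxy)-3,5-dimethoxy-4-methylphenyl]-6-methylhepta-1,5-dien-3-yl (2Z)-2-methylbut-2-enoate F5.
- Buffered desilylation (Bu4NF, AcOH, THF, 0 °C) returns to the route at the target 21.

**Further compounds**

F1 | step 5 | (2Z)-6-methyl-2-(tributylstannyl)hepta-2,5-dien-1-ol | OC/C(=C/CC=C(C)C)[Sn](CCCC)(CCCC)CCCC
F2 | step 9 | (3S)-2-[3,5-dimethoxy-2-(methoxymethoxy)-4-methylphenyl]-6-methylhepta-1,5-dien-3-yl 2-[bis(2,2,2-trifluoroethoxy)phosphoryl]propanoate | C=C(c1cc(OC)c(C)c(OC)c1OCOC)[C@H](CC=C(C)C)OC(=O)C(C)P(=O)(OCC(F)(F)F)OCC(F)(F)F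
F3 | step 10 | 2-[(3S)-3-hydroxy-6-methylhepta-1,5-dien-2-yl]-4,6-dimethoxy-5-methylphenol | C=C(c1cc(OC)c(C)c(OC)c1O)[C@H](CC=C(C)C)O
F4 | step 10 | (3S)-2-[2-(tert-butyldimethylsilyloxy)-3,5-dimethoxy-4-methylphenyl]-6-methylhepta-1,5-dien-3-ol | C=C(c1cc(OC)c(C)c(OC)c1O[Si](C)(C)C(C)(C)C)[C@H](CC=C(C)C)O
F5 | step 10 | (3S)-2-[2-(tert-butyldimethylsilyloxy)-3,5-dimethoxy-4-methylphenyl]-6-methylhepta-1,5-dien-3-yl (2Z)-2-methylbut-2-enoate | C=C(c1cc(OC)c(C)c(OC)c1O[Si](C)(C)C(C)(C)C)[C@H](CC=C(C)C)OC(=O)/C(C)=C\C
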